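**Retrosynthetic overview**
- The C5–OH is installed last, by ketone-directed Ru-catalysed C5–H hydroxylation of the 5-deoxyflavone (7,2'-dihydroxy-8,4',5'-trimethoxyflavone), so no C5 oxygen is carried through the route.
- The 5-deoxyflavone comes from a one-pot Pd-catalysed carbonylative alkyne annulation (o-iodoaryl acetate + CO + aryl acetylene; CO becomes C4), followed by MOM removal.
- The iodoarene comes from C2v-symmetric 2-methoxyresorcinol: mono-iodination desymmetrises it and fixes O1 next to the 8-OMe, which removes the 6-OMe/8-OMe and 2'-OH ring-closure ambiguities of diketone (Baker–Venkataraman/chalcone) routes.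
- The alkyne comes from 2-hydroxy-4,5-dimethoxybenzaldehyde (MOM protection, Ohira–Bestmann homologation).
- Ring order: both benzene rings are bought; the γ-pyranone is the only ring formed (step 5).

Assumption: the target is an achiral flavone with no stereocentre or stereogenic axis, so "single enantiomer" is taken to mean the single constitutional isomer drawn.

**Step 1**
Reactants: 1 2-methoxybenzene-1,3-diol (2-methoxyresorcinol)
Product: 2 4-iodo-2-methoxybenzene-1,3-diol
Conditions: I2 (1.0 equiv), NaHCO3, THF/H2O (1:1), 0 °C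
Reagents that add atoms: iodine, II
Why: Electrophilic aromatic iodination of a C2v-symmetric resorcinol, in which C4 and C6 are equivalent (each ortho to one OH and para to the other) and C5 is meta to both, so one equivalent of iodine gives a single mono-iodide.

**Step 2**
Reactants: 2 4-iodo-2-methoxybenzene-1,3-diol
Product: 3 4-iodo-2-methoxy-1,3-phenylene diacetate
Conditions: Ac2O, pyridine, DMAP (cat.), CH2Cl2, 0 °C to rt
Reagents that add atoms: acetic anhydride, CC(=O)OC(C)=O
Why: Standard O-acylation, which masks both phenols so that oxidative addition in step 5 is clean and the free o-iodophenol cannot divert to a benzofuran.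

**Step 3**
Reactants: 4 2-hydroxy-4,5-dimethoxybenzaldehyde
Product: 5 4,5-dimethoxy-2-(methoxymethoxy)benzaldehyde
Conditions: MOMCl, i-Pr2NEt, CH2Cl2, 0 °C to rt
Reagents that add atoms: chloromethyl methyl ether, COCCl
Why: Williamson-type O-alkylation to a base-stable MOM acetal, which prevents later benzofuran formation from an o-ethynylphenol and survives steps 4 and 5.

**Step 4**
Reactants: 5 4,5-dimethoxy-2-(methoxymethoxy)benzaldehyde
Product: 6 1-ethynyl-4,5-dimethoxy-2-(methoxymethoxy)benzene
Conditions: dimethyl (1-diazo-2-oxopropyl)phosphonate, K2CO3, MeOH, 0 °C to rt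
Reagents that add atoms: Ohira–Bestmann reagent, COP(=O)(OC)C(=[N+]=[N-])C(C)=O
Why: Seyferth–Gilbert homologation in its Ohira–Bestmann form converts the non-enolisable aryl aldehyde into the terminal alkyne under mild K2CO3/MeOH conditions that leave the MOM ether intact.

**Step 5**
Reactants: 3 4-iodo-2-methoxy-1,3-phenylene diacetate; 6 1-ethynyl-4,5-dimethoxy-2-(methoxymethoxy)benzene
Product: 9 7-hydroxy-8-methoxy-2-[4,5-dimethoxy-2-(methoxymethoxy)phenyl]-4H-chromen-4-one, via ynone diacetate 7 (not isolated), via diethylamino enaminone 8 (not isolated)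
Conditions: CO (1 atm), PdCl2(PPh3)2 (5 mol %), dppp (5 mol %), thiourea (5 mol %), Et2NH (5 equiv), DBU (2 equiv), DMF, 40 °C
Reagents that add atoms: carbon monoxide, [C-]#[O+]
Why: Pd-catalysed carbonylative Sonogashira coupling (oxidative addition, CO insertion, alkynylation) gives ynone 7; Et2NH then cleaves both acetates and adds to the ynone to give enaminone 8, whose ortho phenol closes 6-endo by addition–elimination (the amine pathway suppresses 5-exo aurone formation), so the pyranone forms with O1 fixed next to the 8-OMe.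

**Step 6**
Reactants: 9 7-hydroxy-8-methoxy-2-[4,5-dimethoxy-2-(methoxymethoxy)phenyl]-4H-chromen-4-one
Product: 10 7-hydroxy-2-(2-hydroxy-4,5-dimethoxyphenyl)-8-methoxy-4H-chromen-4-one
Conditions: 3 M HCl, MeOH/THF, 50 °C
Reagents that add atoms: none
Why: Acid-catalysed solvolysis of the MOM acetal in methanol, to which the aryl methyl ethers and the chromone are inert.

**Step 7**
Reactants: 10 7-hydroxy-2-(2-hydroxy-4,5-dimethoxyphenyl)-8-methoxy-4H-chromen-4-one
Product: 13 5,7-dihydroxy-2-(2-hydroxy-4,5-dimethoxyphenyl)-8-methoxy-4H-chromen-4-one, via bis(trifluoroacetate) 11 (not isolated), via tris(trifluoroacetate) 12 (not isolated)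
Conditions: (CF3CO)2O, CF3CO2H, rt, 30 min; then [RuCl2(p-cymene)]2 (5 mol %), PhI(OCOCF3)2 (1.5 equiv), 80 °C; then MeOH/H2O, rt
Reagents that add atoms: [bis(trifluoroacetoxy)iodo]benzene (source of the C5 oxygen), O=C(OI(OC(=O)C(F)(F)F)c1ccccc1)C(F)(F)F
Why: Ru(II)-catalysed ketone-directed ortho C–H oxygenation, in which the phenols are masked in situ as trifluoroacetates (11), the chromone C4=O directs carboxylate-assisted cycloruthenation at the peri C5–H (the only C–H able to form a five-membered ruthenacycle), oxidation by the iodine(III) reagent and C–O reductive elimination give the C5 trifluoroacetate 12 (which cannot over-oxidise to the 5,8-quinone), and neutral methanolysis releases the three phenols.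

**Compound list**
1 | 2-methoxybenzene-1,3-diol (2-methoxyresorcinol) | COc1c(O)cccc1O | starting material
2 | 4-iodo-2-methoxybenzene-1,3-diol | COc1c(O)ccc(I)c1O | intermediate
3 | 4-iodo-2-methoxy-1,3-phenylene diacetate | COc1c(OC(C)=O)ccc(I)c1OC(C)=O | intermediate
4 | 2-hydroxy-4,5-dimethoxybenzaldehyde | COc1cc(O)c(C=O)cc1OC | starting material
5 | 4,5-dimethoxy-2-(methoxymethoxy)benzaldehyde | COCOc1cc(OC)c(OC)cc1C=O | intermediate
6 | 1-ethynyl-4,5-dimethoxy-2-(methoxymethoxy)benzene | COCOc1cc(OC)c(OC)cc1C#C | intermediate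
7 | 4-{3-[4,5-dimethoxy-2-(methoxymethoxy)phenyl]prop-2-ynoyl}-2-methoxy-1,3-phenylene diacetate (ynone, formed in the flask in step 5) | COc1c(OC(C)=O)ccc(C(=O)C#Cc2cc(OC)c(OC)cc2OCOC)c1OC(C)=O | intermediate
8 | (E)-3-(diethylamino)-1-(2,4-dihydroxy-3-methoxyphenyl)-3-[4,5-dimethoxy-2-(methoxymethoxy)phenyl]prop-2-en-1-one (enaminone, formed in the flask in step 5) | CCN(CC)/C(=C/C(=O)c1ccc(O)c(OC)c1O)c1cc(OC)c(OC)cc1OCOC | intermediate
9 | 7-hydroxy-8-methoxy-2-[4,5-dimethoxy-2-(methoxymethoxy)phenyl]-4H-chromen-4-one | COCOc1cc(OC)c(OC)cc1-c1cc(=O)c2ccc(O)c(OC)c2o1 | intermediate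
10 | 7-hydroxy-2-(2-hydroxy-4,5-dimethoxyphenyl)-8-methoxy-4H-chromen-4-one | COc1cc(O)c(-c2cc(=O)c3ccc(O)c(OC)c3o2)cc1OC | intermediate
11 | 7,2'-bis(trifluoroacetate) of 10 (formed in the flask in step 7) | COc1cc(OC(=O)C(F)(F)F)c(-c2cc(=O)c3ccc(OC(=O)C(F)(F)F)c(OC)c3o2)cc1OC | intermediate
12 | 5,7,2'-tris(trifluoroacetate) of 13 (formed in the flask in step 7) | COc1cc(OC(=O)C(F)(F)F)c(-c2cc(=O)c3c(OC(=O)C(F)(F)F)cc(OC(=O)C(F)(F)F)c(OC)c3o2)cc1OC | intermediate
13 | 5,7-dihydroxy-2-(2-hydroxy-4,5-dimethoxyphenyl)-8-methoxy-4H-chromen-4-one | COc1cc(O)c(-c2cc(=O)c3c(O)cc(O)c(OC)c3o2)cc1OC | target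

**Totals**
Total step count: 7. Longest linear sequence: 5 steps (1 → 2 → 3 → 9 → 10 → 13, or 4 → 5 → 6 → 9 → 10 → 13).

**Three steps most likely to fail, with fallbacks**

Step 7 (C5–H hydroxylation) is the riskiest. The iodine(III) oxidant in CF3CO2H may oxidise the dimethoxyaryl B ring, or conversion at the weakly directing chromone carbonyl may be low. The fallback replaces direct oxygenation by C–H borylation and oxidation; it sets out from 9 and comes back at 13. Compound 9 is protected at O7 (MOMCl, i-Pr2NEt, CH2Cl2) to give 8-methoxy-7-(methoxymethoxy)-2-[4,5-dimethoxy-2-(methoxymethoxy)phenyl]-4H-chromen-4-one F1. Ketone-directed Ir-catalysed ortho borylation ([Ir(OMe)(cod)]2, AsPh3, B2pin2, octane, 120 °C) gives 8-methoxy-7-(methoxymethoxy)-2-[4,5-dimethoxy-2-(methoxymethoxy)phenyl]-5-(4,4,5,5-tetramethyl-1,3,2-dioxaborolan-2-yl)-4H-chromen-4-one F2. Oxidation with NaBO3·4H2O in THF/H2O at rt gives 5-hydroxy-8-methoxy-7-(methoxymethoxy)-2-[4,5-dimethoxy-2-(methoxymethoxy)phenyl]-4H-chromen-4-one F3. Treatment with 3 M HCl in MeOH at 50 °C removes both MOM groups and gives 13.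

Step 5 (carbonylative annulation) is the second risk. Possible failures are aminocarbonylation of the acyl-palladium by Et2NH, non-carbonylative coupling, or 5-exo closure to the aurone. The fallback builds the carbonyl in by classical carboxylation and makes the ynone by acyl Sonogashira coupling; it sets out from 1 and comes back at 7. Kolbe–Schmitt carboxylation of 1 (KHCO3, CO2, H2O, reflux; again a single isomer by symmetry) gives 2,4-dihydroxy-3-methoxybenzoic acid F4. Ac2O/pyridine gives 2,4-diacetoxy-3-methoxybenzoic acid F5. SOCl2 with catalytic DMF in CH2Cl2 at reflux gives 2,4-diacetoxy-3-methoxybenzoyl chloride F6. Coupling of F6 with alkyne 6 (PdCl2(PPh3)2, CuI, Et3N, THF, rt) gives ynone 7, which is now isolated and closed to 9 with Et2NH/DBU in DMF at 40 °C, without palladium or CO.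

Step 1 (mono-iodination) is the third risk. Over-iodination to the 4,6-diiodide and air oxidation of the electron-rich iodoresorcinol can erode the yield. The fallback enforces mono-substitution by directed ortho-metalation; it sets out from 1 and comes back at 2. MOMCl/i-Pr2NEt in CH2Cl2 gives 2-methoxy-1,3-bis(methoxymethoxy)benzene F7. Lithiation ortho to an OMOM group (n-BuLi, THF, 0 °C) and an I2 quench give 1-iodo-3-methoxy-2,4-bis(methoxymethoxy)benzene F8. Treatment with 3 M HCl in MeOH at rt gives 2.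

**Further compounds**
F1 | step 7 | 8-methoxy-7-(methoxymethoxy)-2-[4,5-dimethoxy-2-(methoxymethoxy)phenyl]-4H-chromen-4-one | COCOc1cc(OC)c(OC)cc1-c1cc(=O)c2ccc(OCOC)c(OC)c2o1
F2 | step 7 | 8-methoxy-7-(methoxymethoxy)-2-[4,5-dimethoxy-2-(methoxymethoxy)phenyl]-5-(4,4,5,5-tetramethyl-1,3,2-dioxaborolan-2-yl)-4H-chromen-4-one | COCOc1cc(OC)c(OC)cc1-c1cc(=O)c2c(B3OC(C)(C)C(C)(C)O3)cc(OCOC)c(OC)c2o1
F3 | step 7 | 5-hydroxy-8-methoxy-7-(methoxymethoxy)-2-[4,5-dimethoxy-2-(methoxymethoxy)phenyl]-4H-chromen-4-one | COCOc1cc(OC)c(OC)cc1-c1cc(=O)c2c(O)cc(OCOC)c(OC)c2o1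
F4 | step 5 | 2,4-dihydroxy-3-methoxybenzoic acid | COc1c(O)ccc(C(=O)O)c1O
F5 | step 5 | 2,4-diacetoxy-3-methoxybenzoic acid | COc1c(OC(C)=O)ccc(C(=O)O)c1OC(C)=O
F6 | step 5 | 2,4-diacetoxy-3-methoxybenzoyl chloride | COc1c(OC(C)=O)ccc(C(Cl)=O)c1OC(C)=O
F7 | step 1 | 2-methoxy-1,3-bis(methoxymethoxy)benzene | COCOc1cccc(OCOC)c1OC
F8 | step 1 | 1-iodo-3-methoxy-2,4-bis(methoxymethoxy)benzene | COCOc1ccc(I)c(OCOC)c1OC
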